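## The problem

- The target is an achiral homoisoflavonoid: a γ-pyranone (ring C) fused to a benzene ring (ring A), with a 4-methoxybenzyl group (ring B) on C3.
- All the difficulty lies in ring A, where every carbon is substituted and no two substituents are alike: C4a acyl, C5 OCH3, C6 CH3, C7 OH, C8 CHO, C8a O1.
- Ring A is a phloroglucinol whose three oxygens are in three different states (ring oxygen O1, methyl ether O5, free phenol O7), alternating with three different carbon substituents.
- A route from a preformed phloroglucinol must choose three times between near-equivalent sites: which ortho hydroxyl closes ring C (6-methyl or 8-methyl chromone), which hydroxyl is methylated, and where the carbon groups go. The oxygen to be methylated, O5, is the chelated and least reactive one.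
- Sensitive groups: the salicylaldehyde unit at C7/C8, the electrophilic C2 of the pyranone (opened by hydroxide or amines), and the C5 methyl ether peri to C4=O (cleaved by strong Lewis acids).
- The feature that opens a different plan is the pattern C5(O)–C6(CH3)–C7(O)–C8(H) lying between C4a and C8a, the two carbons shared with ring C. This is the pattern delivered when a ketene carbonyl carbon (C5), a siloxyalkyne CH3C≡C–OSi (C6, C7) and a former diazo carbon (C8) are joined to a C=C bond (C8a=C4a). That C=C bond can be the C2=C3 bond of a monocyclic γ-pyranone with H on C3.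
- Ring A can therefore be built onto a simple pyranone with all three oxygens differentiated from the start. The formyl group then enters last at C8, the only free position and ortho to O7–H.

## Retrosynthesis

**21 to 19.** The C8–CHO bond is cut first because the aldehyde is the most fragile group. In 19, C8 is the only unsubstituted carbon of ring A and is ortho to the free O7–H, so ortho-formylation (Duff reaction, via aldimine 20) has no regiochemical choice.

**19 to 18 to 17.** The O5–CH3 and O7–Si bonds are cut. In 17 the two ring A oxygens are already different: O5–H is free and O7 is a triisopropylsilyl ether. Methylation of the only free hydroxyl followed by fluoride needs no selectivity. The forward methylation must spare the aryl silyl ether.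

**17 to 8 + 12 (key disconnection).** All of ring A is taken apart: C4a–C5, C5–C6 and C7–C8 are cut, and C8–C8a is traced back to a 1,2-shift.
- C5 and C8 are the carbonyl and diazo carbons of the diazoacetyl group of 8; C6 and C7 are the carbons of siloxyalkyne 12; C4a and C8a are C3 and C2 of the pyranone of 8.
- The precursor is a monocyclic pyranone with one side chain, much simpler than a differentiated, fully substituted arene.
- Against stepwise substitution of a phloroglucinol, this cut makes O1, O5 and O7 inequivalent by origin (ring oxygen, ketene carbonyl, silyl ether) and fixes the methyl group through alkyne polarity.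
- The forward reaction is a cascade: Wolff rearrangement to ketene 13, [2+2] cycloaddition to cyclobutenone 14, 4π opening to dienylketene 15, 6π closure to dienone 16, and tautomerisation to 17.

**8 to 6 to 4.** The diazoketone comes from acid 6 through acid chloride 7 and (trimethylsilyl)diazomethane. Acid 6 comes from oxidation of the hydroxymethyl group of 4 through aldehyde 5. No carbon skeleton is built here.

**4 to 2 + 3, and 2 to 1.** The benzyl–pyranone bond is cut to enol triflate 2 and 4-methoxybenzylzinc chloride 3 (Negishi coupling). Triflate 2 comes from kojic acid 1. Its enolic hydroxyl sits on the carbon that becomes C3 of the target, and its hydroxymethyl carbon becomes C8 after the Wolff shift.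

**12 to 9.** The siloxyalkyne comes from propyne 9 by oxidation of acetylide 10 to ynolate 11 and O-silylation.

## Roads not taken

**Alternative 1:** the obvious route, closing ring C on a preformed acylphloroglucinol.
- Cut: C4–C4a (acylation of 2,4,6-trihydroxytoluene A1 with 3-(4-methoxyphenyl)propanoic acid A2 to ketone A3), then O1–C2 and C2–C3.
- Forward key step: one-carbon insertion and cyclisation of A3 with a formamide-derived electrophile.
- Why the chosen plan is better: A3 has two non-equivalent chelated ortho hydroxyls, so closure can give the 6-methyl chromone A4 and the 8-methyl isomer A5. In A4 the hydroxyl to be methylated (O5) is the unreactive chelated one, which forces protection of O7, methylation and deprotection before formylation. The chosen plan has no isomer question and no protecting group beyond the silyl group that the alkyne brings.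

**Alternative 2:** ring A from a 2-pyranone by Diels–Alder reaction and loss of CO2.
- Cut: C4a–C5 and C6–C7.
- Forward key step: inverse-demand cycloaddition of the fused pyranone A6 with 1,1-dimethoxyprop-1-ene A7, then loss of CO2 and methanol, which sets C5–OCH3 and C6–CH3 in one step.
- Why the chosen plan is better: C7 of the chromone is inherited from C6 of the 2-pyranone ring. In the accessible A6 that carbon bears methyl, and the product is the 6,7-dimethyl compound A8. In a 1,3,5-trioxygenated ring any four contiguous carbons hold two oxygenated carbons, so the diene would have to be a 6-alkoxy-2-pyranone. That is a glutaconic anhydride enol ether: hydrolytically fragile and electronically mismatched for inverse demand. The chosen benzannulation brings O7 on the alkyne.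

**Alternative 3:** biomimetic Claisen closure of ring A on a pyranone.
- Cut: C5–C6.
- Forward key step: base-mediated intramolecular Claisen condensation of keto ester A9, giving diol A4 after enolisation.
- Why the chosen plan is better: this fixes the C-methyl position, but O5 and O7 emerge as two free hydroxyls, so the protect–methylate–deprotect sequence of alternative 1 returns. A9 is a tetrasubstituted pyranone with two different side chains and needs a longer run-up than 8.

Key step: step 6

Assumption: reagent 3 and a THF solution of propyne 9 are used as purchased; the target has no stereocentre, and the one stereocentre of intermediate 14 is racemic and disappears in the same step.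

## Route

Step 1
Reactants: 1 kojic acid (5-hydroxy-2-(hydroxymethyl)-4H-pyran-4-one)
Product: 2 6-(hydroxymethyl)-4-oxo-4H-pyran-3-yl trifluoromethanesulfonate
Conditions: PhNTf2, Et3N, DMF, 0 to 23 °C
Reagents that add atoms: N-phenylbis(trifluoromethanesulfonimide), O=S(=O)(N(c1ccccc1)S(=O)(=O)C(F)(F)F)C(F)(F)F
Why: Chemoselective O-triflation: the acidic enolic hydroxyl is deprotonated by Et3N and sulfonylated by the mild triflyl donor, which should leave the neutral primary alcohol untouched.

Step 2
Reactants: 2 6-(hydroxymethyl)-4-oxo-4H-pyran-3-yl trifluoromethanesulfonate; 3 4-methoxybenzylzinc chloride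
Product: 4 2-(hydroxymethyl)-5-(4-methoxybenzyl)-4H-pyran-4-one
Conditions: 3 (2.2 equiv), Pd(OAc)2 (5 mol %), SPhos (10 mol %), THF, 23 to 50 °C
Reagents that add atoms: none
Why: Negishi coupling: zerovalent palladium inserts into the electron-poor enol triflate, the benzylzinc (no β-hydrogen) transmetalates, and reductive elimination forms the C–C bond. Organozinc halides tolerate a free hydroxyl and do not add to the pyranone; the excess of 3 allows for slow protonolysis.

Step 3
Reactants: 4 2-(hydroxymethyl)-5-(4-methoxybenzyl)-4H-pyran-4-one
Product: 6 5-(4-methoxybenzyl)-4-oxo-4H-pyran-2-carboxylic acid, via pyranone-2-carbaldehyde 5 (not isolated)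
Conditions: TEMPO (20 mol %), PhI(OAc)2 (2.2 equiv), MeCN/H2O 1:1, 23 °C
Reagents that add atoms: water, O
Why: Oxoammonium oxidation of the primary alcohol to aldehyde 5, whose hydrate (favoured by the electron-poor pyranone) is oxidised on to the acid. The anisole ring and the diarylmethane-type CH2 should be spared.

Step 4
Reactants: 6 5-(4-methoxybenzyl)-4-oxo-4H-pyran-2-carboxylic acid
Product: 8 2-(2-diazoacetyl)-5-(4-methoxybenzyl)-4H-pyran-4-one, via acid chloride 7 (not isolated)
Conditions: (COCl)2, DMF (cat.), CH2Cl2, 0 to 23 °C, evaporate; TMSCHN2 (2 equiv), THF/MeCN, 0 °C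
Reagents that add atoms: (trimethylsilyl)diazomethane, C[Si](C)(C)C=[N+]=[N-]
Why: Arndt–Eistert-type diazoketone synthesis by C-acylation of the diazoalkane. Acid chloride 7 has no α-hydrogen, so no ketene pathway competes, and the silyl group is lost to chloride.

Step 5
Reactants: 9 propyne
Product: 12 triisopropyl(prop-1-yn-1-yloxy)silane, via 1-propynyllithium 10 (not isolated), via lithium prop-1-yn-1-olate 11 (not isolated)
Conditions: n-BuLi, THF, −78 °C; t-BuOOLi [from t-BuOOH and LiN(SiMe3)2], −78 to 0 °C; i-Pr3SiOTf, −78 °C
Reagents that add atoms: tert-butyl hydroperoxide, CC(C)(C)OO; triisopropylsilyl trifluoromethanesulfonate, CC(C)[Si](OS(=O)(=O)C(F)(F)F)(C(C)C)C(C)C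
Why: Acetylide 10 attacks the electrophilic oxygen of lithium tert-butyl peroxide to give ynolate 11. The bulky silyl triflate traps 11 on oxygen, giving an isolable siloxyalkyne.

Step 6
Reactants: 8 2-(2-diazoacetyl)-5-(4-methoxybenzyl)-4H-pyran-4-one; 12 triisopropyl(prop-1-yn-1-yloxy)silane
Product: 17 5-hydroxy-3-(4-methoxybenzyl)-6-methyl-7-(triisopropylsilyloxy)-4H-chromen-4-one, via pyranonylketene 13 (not isolated), via siloxycyclobutenone 14 (not isolated), via dienylketene 15 (not isolated), via 4aH-dienone tautomer 16 (not isolated)
Conditions: 12 (1.5 equiv), hν (365 nm LED), ClCH2CH2Cl, 23 °C; then 80 °C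
Reagents that add atoms: none
Why: Irradiation at a wavelength where essentially only the diazocarbonyl group is expected to absorb should cause Wolff rearrangement of 8 (loss of N2, 1,2-shift of the pyranon-2-yl group) to vinylketene 13, which the electron-rich alkyne 12 traps at 23 °C by [2+2] cycloaddition as cyclobutenone 14. On warming, 14 should undergo conrotatory 4π ring opening to dienylketene 15 and disrotatory 6π electrocyclisation onto the pyranone C3–H carbon (the future C4a) to give dienone 16, which enolises to the chelated phenol 17. The closest known reaction type is the Danheiser benzannulation in its diazoketone variant, which turns alkenyl and heteroaryl diazomethyl ketones and siloxyalkynes into 3-siloxyphenols. Ring A is the only ring closed, by 6π electrocyclisation followed by tautomerisation, and no stereocentre remains. The orientation of the [2+2] step is set by polarity: the nucleophilic methyl-bearing alkyne carbon bonds to the electrophilic ketene carbonyl carbon, which places CH3 on C6 between O5 and O7. The direction of ring fusion is set by the substrate: the ketenyl carbon sits on pyranone C2, whose only ring carbon neighbour is C3–H, so O1 must end on C8a. Because all of 13 is consumed by [2+2] before heating, the phenol of 17 never meets free ketene. The three oxygens of ring A emerge as ring oxygen, free phenol and silyl ether.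

Step 7
Reactants: 17 5-hydroxy-3-(4-methoxybenzyl)-6-methyl-7-(triisopropylsilyloxy)-4H-chromen-4-one
Product: 18 5-methoxy-3-(4-methoxybenzyl)-6-methyl-7-(triisopropylsilyloxy)-4H-chromen-4-one
Conditions: MeI, K2CO3, acetone, 56 °C
Reagents that add atoms: iodomethane, CI
Why: Williamson methylation of the only free hydroxyl. The chelated O5–H needs carbonate at reflux; the hindered aryl triisopropylsilyl ether should persist in anhydrous acetone.

Step 8
Reactants: 18 5-methoxy-3-(4-methoxybenzyl)-6-methyl-7-(triisopropylsilyloxy)-4H-chromen-4-one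
Product: 19 7-hydroxy-5-methoxy-3-(4-methoxybenzyl)-6-methyl-4H-chromen-4-one
Conditions: TBAF, AcOH, THF, 0 °C
Reagents that add atoms: none
Why: Fluoride cleavage of the aryl silyl ether, driven by the Si–F bond. Acetic acid buffers the phenoxide so that C2 of the pyranone is not attacked.

Step 9
Reactants: 19 7-hydroxy-5-methoxy-3-(4-methoxybenzyl)-6-methyl-4H-chromen-4-one
Product: 21 7-hydroxy-5-methoxy-3-(4-methoxybenzyl)-6-methyl-4-oxo-4H-chromene-8-carbaldehyde, via N-methyl aldimine 20 (not isolated)
Conditions: (CH2)6N4, AcOH, 100 °C; then 3 M HCl, 80 °C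
Reagents that add atoms: hexamethylenetetramine, C1N2CN3CN1CN(C2)C3; water, O
Why: Duff reaction: the phenol attacks the iminium from protonated hexamethylenetetramine at C8, the only free ring A carbon and ortho to O7–H. The benzylic amine is oxidised in situ to aldimine 20 and hydrolysed; the anisyl ring is not activated enough to react under these conditions.

## Compound list

1 | kojic acid (5-hydroxy-2-(hydroxymethyl)-4H-pyran-4-one) | O=c1cc(CO)occ1O | starting material
2 | 6-(hydroxymethyl)-4-oxo-4H-pyran-3-yl trifluoromethanesulfonate | O=c1cc(CO)occ1OS(=O)(=O)C(F)(F)F | intermediate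
3 | 4-methoxybenzylzinc chloride | COc1ccc(C[Zn]Cl)cc1 | starting material
4 | 2-(hydroxymethyl)-5-(4-methoxybenzyl)-4H-pyran-4-one | COc1ccc(Cc2coc(CO)cc2=O)cc1 | intermediate
5 | 5-(4-methoxybenzyl)-4-oxo-4H-pyran-2-carbaldehyde | COc1ccc(Cc2coc(C=O)cc2=O)cc1 | intermediate (not isolated)
6 | 5-(4-methoxybenzyl)-4-oxo-4H-pyran-2-carboxylic acid | COc1ccc(Cc2coc(C(=O)O)cc2=O)cc1 | intermediate
7 | 5-(4-methoxybenzyl)-4-oxo-4H-pyran-2-carbonyl chloride | COc1ccc(Cc2coc(C(=O)Cl)cc2=O)cc1 | intermediate (not isolated)
8 | 2-(2-diazoacetyl)-5-(4-methoxybenzyl)-4H-pyran-4-one | COc1ccc(Cc2coc(C(=O)C=[N+]=[N-])cc2=O)cc1 | intermediate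
9 | propyne | CC#C | starting material
10 | 1-propynyllithium | CC#C[Li] | intermediate (not isolated)
11 | lithium prop-1-yn-1-olate | CC#C[O-].[Li+] | intermediate (not isolated)
12 | triisopropyl(prop-1-yn-1-yloxy)silane | CC#CO[Si](C(C)C)(C(C)C)C(C)C | intermediate
13 | 2-[5-(4-methoxybenzyl)-4-oxo-4H-pyran-2-yl]ethen-1-one (pyranonylketene) | COc1ccc(Cc2coc(C=C=O)cc2=O)cc1 | intermediate (not isolated)
14 | 4-[5-(4-methoxybenzyl)-4-oxo-4H-pyran-2-yl]-2-methyl-3-(triisopropylsilyloxy)cyclobut-2-en-1-one (racemic) | COc1ccc(Cc2coc(C3C(=O)C(C)=C3O[Si](C(C)C)(C(C)C)C(C)C)cc2=O)cc1 | intermediate (not isolated)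
15 | 4-[5-(4-methoxybenzyl)-4-oxo-4H-pyran-2-yl]-2-methyl-3-(triisopropylsilyloxy)buta-1,3-dien-1-one, pyranonyl group cis to the ketene-bearing carbon | COc1ccc(Cc2coc(/C=C(O[Si](C(C)C)(C(C)C)C(C)C)\C(C)=C=O)cc2=O)cc1 | intermediate (not isolated)
16 | 3-(4-methoxybenzyl)-6-methyl-7-(triisopropylsilyloxy)-4aH-chromene-4,5-dione (racemic) | COc1ccc(CC2=COC3=CC(O[Si](C(C)C)(C(C)C)C(C)C)=C(C)C(=O)C3C2=O)cc1 | intermediate (not isolated)
17 | 5-hydroxy-3-(4-methoxybenzyl)-6-methyl-7-(triisopropylsilyloxy)-4H-chromen-4-one | COc1ccc(Cc2coc3cc(O[Si](C(C)C)(C(C)C)C(C)C)c(C)c(O)c3c2=O)cc1 | intermediate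
18 | 5-methoxy-3-(4-methoxybenzyl)-6-methyl-7-(triisopropylsilyloxy)-4H-chromen-4-one | COc1ccc(Cc2coc3cc(O[Si](C(C)C)(C(C)C)C(C)C)c(C)c(OC)c3c2=O)cc1 | intermediate
19 | 7-hydroxy-5-methoxy-3-(4-methoxybenzyl)-6-methyl-4H-chromen-4-one | COc1ccc(Cc2coc3cc(O)c(C)c(OC)c3c2=O)cc1 | intermediate
20 | 7-hydroxy-5-methoxy-3-(4-methoxybenzyl)-6-methyl-8-[(methylimino)methyl]-4H-chromen-4-one | COc1ccc(Cc2coc3c(C=NC)c(O)c(C)c(OC)c3c2=O)cc1 | intermediate (not isolated)
21 | 7-hydroxy-5-methoxy-3-(4-methoxybenzyl)-6-methyl-4-oxo-4H-chromene-8-carbaldehyde | COc1ccc(Cc2coc3c(C=O)c(O)c(C)c(OC)c3c2=O)cc1 | target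

## Step count and risk

Total steps: 9. Longest linear sequence: 8 (steps 1 to 4 and 6 to 9, from kojic acid 1); step 5 is a one-step branch.

**Step 6 (key step).**
- What may go wrong: the γ-pyranone, and later the accumulating 5-hydroxychromone, may compete for light, causing pyranone photoisomerisation or a stalled Wolff rearrangement. Ketene 13 may also be lost to dimerisation or adventitious water before the [2+2] step.
- Fallback (light-free generation of the same ketene): it sets out from 8. Silver-catalysed Wolff rearrangement in the dark (AgO2CPh, Et3N, THF/H2O; Arndt–Eistert homologation) should give [5-(4-methoxybenzyl)-4-oxo-4H-pyran-2-yl]acetic acid F1. Oxalyl chloride converts it into [5-(4-methoxybenzyl)-4-oxo-4H-pyran-2-yl]acetyl chloride F2. Slow addition of F2 to i-Pr2NEt and 12 in toluene at 80 °C releases 13 by dehydrochlorination, and the same thermal cascade brings the route back at 17.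

**Step 2.**
- What may go wrong: protonolysis of the benzylzinc by the free hydroxyl, homocoupling of 3, or slow transmetalation onto the pyranonyl palladium species.
- Fallback (a different C–C bond formation): it sets out from 2. Nozaki–Hiyama–Kishi addition to 4-methoxybenzaldehyde (CrCl2, NiCl2 cat., DMF) should give 2-(hydroxymethyl)-5-[hydroxy(4-methoxyphenyl)methyl]-4H-pyran-4-one F3. Ionic deoxygenation of its anisyl-stabilised benzylic alcohol (Et3SiH, CF3CO2H, CH2Cl2) returns to the route at 4.

**Step 7.**
- What may go wrong: carbonate-induced loss of the silyl group during the slow methylation of the chelated hydroxyl, followed by methylation of O7.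
- Fallback (protection reversed to exploit the chelation): it sets out from 17. TBAF gives 5,7-dihydroxy-3-(4-methoxybenzyl)-6-methyl-4H-chromen-4-one F4. MOMCl with i-Pr2NEt reacts only at the non-chelated O7 to give 5-hydroxy-7-(methoxymethoxy)-3-(4-methoxybenzyl)-6-methyl-4H-chromen-4-one F5. Me2SO4 with K2CO3 in refluxing acetone gives 5-methoxy-7-(methoxymethoxy)-3-(4-methoxybenzyl)-6-methyl-4H-chromen-4-one F6. HCl in methanol returns to the route at 19.

**Step 9.**
- What may go wrong: stalling at the aminomethyl stage, because the in situ oxidation to the aldimine is inefficient on a chromone-deactivated phenol, or competing aminomethylation of the anisyl ring.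
- Fallback (halogenation then carbonylation): it sets out from 19. N-bromosuccinimide in MeCN should brominate the only free, most activated position to give 8-bromo-7-hydroxy-5-methoxy-3-(4-methoxybenzyl)-6-methyl-4H-chromen-4-one F7. Palladium-catalysed reductive carbonylation (Pd(OAc)2, di(1-adamantyl)-n-butylphosphine, CO/H2, TMEDA, toluene, 100 °C) returns to the route at 21.

## Further compounds

F1 | step 6 | [5-(4-methoxybenzyl)-4-oxo-4H-pyran-2-yl]acetic acid | COc1ccc(Cc2coc(CC(=O)O)cc2=O)cc1
F2 | step 6 | [5-(4-methoxybenzyl)-4-oxo-4H-pyran-2-yl]acetyl chloride | COc1ccc(Cc2coc(CC(=O)Cl)cc2=O)cc1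
F3 | step 2 | 2-(hydroxymethyl)-5-[hydroxy(4-methoxyphenyl)methyl]-4H-pyran-4-one (racemic) | COc1ccc(C(O)c2coc(CO)cc2=O)cc1
F4 | step 7 | 5,7-dihydroxy-3-(4-methoxybenzyl)-6-methyl-4H-chromen-4-one | COc1ccc(Cc2coc3cc(O)c(C)c(O)c3c2=O)cc1
F5 | step 7 | 5-hydroxy-7-(methoxymethoxy)-3-(4-methoxybenzyl)-6-methyl-4H-chromen-4-one | COc1ccc(Cc2coc3cc(OCOC)c(C)c(O)c3c2=O)cc1
F6 | step 7 | 5-methoxy-7-(methoxymethoxy)-3-(4-methoxybenzyl)-6-methyl-4H-chromen-4-one | COc1ccc(Cc2coc3cc(OCOC)c(C)c(OC)c3c2=O)cc1
F7 | step 9 | 8-bromo-7-hydroxy-5-methoxy-3-(4-methoxybenzyl)-6-methyl-4H-chromen-4-one | COc1ccc(Cc2coc3c(Br)c(O)c(C)c(OC)c3c2=O)cc1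
A1 | alternative 1 | 2,4,6-trihydroxytoluene | Cc1c(O)cc(O)cc1O
A2 | alternative 1 | 3-(4-methoxyphenyl)propanoic acid | COc1ccc(CCC(=O)O)cc1
A3 | alternative 1 | 3-(4-methoxyphenyl)-1-(2,4,6-trihydroxy-3-methylphenyl)propan-1-one | COc1ccc(CCC(=O)c2c(O)cc(O)c(C)c2O)cc1
A4 | alternative 1 | 5,7-dihydroxy-3-(4-methoxybenzyl)-6-methyl-4H-chromen-4-one | COc1ccc(Cc2coc3cc(O)c(C)c(O)c3c2=O)cc1
A5 | alternative 1 | 5,7-dihydroxy-3-(4-methoxybenzyl)-8-methyl-4H-chromen-4-one | COc1ccc(Cc2coc3c(C)c(O)cc(O)c3c2=O)cc1
A6 | alternative 2 | 3-(4-methoxybenzyl)-7-methyl-4H,5H-pyrano[4,3-b]pyran-4,5-dione | COc1ccc(CC2=COC3=C(C2=O)C(=O)OC(C)=C3)cc1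
A7 | alternative 2 | 1,1-dimethoxyprop-1-ene | CC=C(OC)OC
A8 | alternative 2 | 5-methoxy-3-(4-methoxybenzyl)-6,7-dimethyl-4H-chromen-4-one | COc1ccc(Cc2coc3cc(C)c(C)c(OC)c3c2=O)cc1
A9 | alternative 3 | methyl 5-(4-methoxybenzyl)-4-oxo-2-(2-oxobutyl)-4H-pyran-3-carboxylate | CCC(=O)Cc1occ(Cc2ccc(OC)cc2)c(=O)c1C(=O)OC
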